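The dihydropyran ring of the chroman is cut across C3–C4 and O1–C8a. This exploits the fact that O1, quaternary C2 and C3 form a contiguous triad that maps onto an enantiopure 2,2-disubstituted oxirane, while benzylic C4 and aryl C8a sit 1,3 on the arene as a benzylic bromide and an aryl bromide. In one flask the benzylic Grignard reagent opens silylated (R)-2-methylglycidol at CH2 with release of ring strain (C3–C4), and the tertiary alkoxide thus unmasked is arylated by palladium (O1–C8a): a [3+3] annulation that carries C2 over intact. C–H borylation at C6, two Wittig reactions and asymmetric 1,4-arylation of a 6-prenylchromone finish the flavanone.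

Key step: step 4

Remark: (R)-2-methylglycidol is taken as a commercial enantiopure building block; its O-silyl ether has the same spatial arrangement and is called (S) only because silylation reverses the CIP ranking of the two CH2 groups.

Step 1
Reactants: 1 2-bromo-3-methylphenol
Product: 2 (2-bromo-3-methylphenoxy)triisopropylsilane
Conditions: i-Pr3SiCl, imidazole, DMF, rt
Reagents that add atoms: triisopropylsilyl chloride, CC(C)[Si](Cl)(C(C)C)C(C)C
Why: Imidazole-promoted silylation of the phenol installs a bulky silyl ether that should withstand the organomagnesium, carbonate and ylide steps ahead and fall to fluoride at the end.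

Step 2
Reactants: 2 (2-bromo-3-methylphenoxy)triisopropylsilane
Product: 3 [2-bromo-3-(bromomethyl)phenoxy]triisopropylsilane
Conditions: NBS, AIBN (cat.), PhCF3, 85 °C
Reagents that add atoms: N-bromosuccinimide, O=C1CCC(=O)N1Br
Why: Wohl–Ziegler radical bromination should be selective for the benzylic methyl group, whose C–H bond is the weakest in the molecule.

Step 3
Reactants: 4 (R)-2-methylglycidol
Product: 5 (S)-triethyl[(2-methyloxiran-2-yl)methoxy]silane
Conditions: Et3SiCl, imidazole, CH2Cl2, 0 °C
Reagents that add atoms: chlorotriethylsilane, CC[Si](Cl)(CC)CC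
Why: Silylation of the primary alcohol leaves the oxirane untouched, prevents Payne-type equilibration and alkoxide interference in the annulation, and gives a triethylsilyl ether that can later be oxidised directly.

Step 4
Reactants: 3 [2-bromo-3-(bromomethyl)phenoxy]triisopropylsilane; 5 (S)-triethyl[(2-methyloxiran-2-yl)methoxy]silane
Product: 8 (S)-2-methyl-2-[(triethylsilyloxy)methyl]-8-(triisopropylsilyloxy)chroman, via benzylic Grignard reagent 6 (not isolated), via bromomagnesium tertiary alkoxide 7 (not isolated)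
Conditions: Mg, Et2O, 0 °C; then 5, CuI (10 mol %), THF, −40 → 0 °C; then Cs2CO3, Pd(OAc)2 (5 mol %), rac-2-(di-tert-butylphosphino)-1,1'-binaphthyl, toluene, 80 °C
Reagents that add atoms: none
Why: Magnesium inserts into the benzylic C–Br bond much faster than into the aryl C–Br bond, and the benzylic cuprate formed with CuI attacks the unsubstituted ring carbon of oxirane 5 in an SN2 reaction driven by release of oxirane ring strain, which forms C3–C4 and unmasks the tertiary alkoxide 7. Zerovalent palladium then inserts into the C8a–Br bond, the tethered alkoxide replaces bromide on divalent palladium, and C–O reductive elimination forms O1–C8a. The closest known reaction types are the CuI-catalysed opening of 2,2-disubstituted oxiranes by Grignard reagents and the palladium-catalysed intramolecular etherification of aryl bromides by tertiary alcohols, run here in one flask as a formal [3+3] annulation. The dihydropyran ring is closed in the second event, by intramolecular C(sp2)–O reductive elimination from a seven-membered aryl(alkoxo)palladium chelate, the first bond being made intermolecularly. No stereocentre is created: C2 is the quaternary oxirane carbon of 5 and none of its four bonds is touched, so its configuration is transferred unchanged. The step needs attack at CH2 and not at the quaternary carbon (secured by sterics and by cuprate instead of Lewis-acid opening), survival of the aryl bromide through the organomagnesium stage (secured by the rate gap between benzylic and aryl insertion) and etherification without β-hydride elimination (impossible for a tertiary alkoxide).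

Step 5
Reactants: 8 (S)-2-methyl-2-[(triethylsilyloxy)methyl]-8-(triisopropylsilyloxy)chroman
Product: 9 (S)-2-methyl-6-(4,4,5,5-tetramethyl-1,3,2-dioxaborolan-2-yl)-2-[(triethylsilyloxy)methyl]-8-(triisopropylsilyloxy)chroman
Conditions: B2pin2, [Ir(OMe)(cod)]2 (1.5 mol %), 4,4'-di-tert-butyl-2,2'-bipyridine, THF, 80 °C
Reagents that add atoms: bis(pinacolato)diboron, CC1(C)OB(OC1(C)C)B1OC(C)(C)C(C)(C)O1
Why: Iridium-catalysed C–H borylation is ruled by sterics, and C6–H is the only aromatic C–H of 8 without an ortho substituent (C5–H lies next to the ring fusion, C7–H next to the silyloxy group), so boron should enter para to O1 where the flavanone is to be attached.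

Step 6
Reactants: 9 (S)-2-methyl-6-(4,4,5,5-tetramethyl-1,3,2-dioxaborolan-2-yl)-2-[(triethylsilyloxy)methyl]-8-(triisopropylsilyloxy)chroman
Product: 10 (S)-2-methyl-6-(4,4,5,5-tetramethyl-1,3,2-dioxaborolan-2-yl)-8-(triisopropylsilyloxy)chroman-2-carbaldehyde
Conditions: (COCl)2, DMSO, CH2Cl2, −78 → −30 °C; then Et3N, −78 °C → rt
Reagents that add atoms: none
Why: Primary triethylsilyl ethers are cleaved by the chlorosulfonium reagent and oxidised in the same Swern operation, which should give the aldehyde directly while the aryl silyl ether and the boronate stay inert and the α-quaternary centre cannot epimerise.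

Step 7
Reactants: 10 (S)-2-methyl-6-(4,4,5,5-tetramethyl-1,3,2-dioxaborolan-2-yl)-8-(triisopropylsilyloxy)chroman-2-carbaldehyde
Product: 11 (E)-3-[(S)-2-methyl-6-(4,4,5,5-tetramethyl-1,3,2-dioxaborolan-2-yl)-8-(triisopropylsilyloxy)chroman-2-yl]prop-2-enal
Conditions: Ph3P=CHCHO, toluene, 80 °C
Reagents that add atoms: (triphenylphosphoranylidene)acetaldehyde, O=CC=P(c1ccccc1)(c1ccccc1)c1ccccc1
Why: Wittig reaction of the stabilised formylmethylene ylide with the non-enolisable aldehyde should give the (E)-enal, as stabilised ylides do.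

Step 8
Reactants: 11 (E)-3-[(S)-2-methyl-6-(4,4,5,5-tetramethyl-1,3,2-dioxaborolan-2-yl)-8-(triisopropylsilyloxy)chroman-2-yl]prop-2-enal
Product: 12 (S)-2-methyl-2-[(1E)-4-methylpenta-1,3-dien-1-yl]-6-(4,4,5,5-tetramethyl-1,3,2-dioxaborolan-2-yl)-8-(triisopropylsilyloxy)chroman
Conditions: i-PrPPh3I, n-BuLi, THF, 0 °C; then 11, −78 °C → rt
Reagents that add atoms: isopropyltriphenylphosphonium iodide, CC(C)[P+](c1ccccc1)(c1ccccc1)c1ccccc1.[I-]
Why: Wittig reaction of the non-stabilised isopropylidene ylide adds 1,2 to the enal and creates a terminus that has no geometry of its own, so the diene should form with the (E) double bond of step 7 unchanged.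

Step 9
Reactants: 12 (S)-2-methyl-2-[(1E)-4-methylpenta-1,3-dien-1-yl]-6-(4,4,5,5-tetramethyl-1,3,2-dioxaborolan-2-yl)-8-(triisopropylsilyloxy)chroman
Product: 13 {(S)-2-methyl-2-[(1E)-4-methylpenta-1,3-dien-1-yl]-8-(triisopropylsilyloxy)chroman-6-yl}boronic acid
Conditions: NaIO4, NH4OAc, acetone/H2O, rt
Reagents that add atoms: water, O
Why: Periodate cleaves the pinacol released in the hydrolysis equilibrium and so drives the boronate to the free boronic acid under near-neutral conditions that should spare the diene, the tertiary allylic aryl ether and the silyl ether.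

Step 10
Reactants: 14 2,4,6-trihydroxyacetophenone
Product: 15 1-{2,4-bis[(tert-butyldimethylsilyl)oxy]-6-hydroxyphenyl}ethanone
Conditions: TBSCl (2.1 equiv), imidazole, DMF, 0 °C → rt
Reagents that add atoms: tert-butyldimethylsilyl chloride, CC(C)(C)[Si](C)(C)Cl
Why: Silylation takes the para hydroxyl and one of the two equivalent ortho hydroxyls, while the remaining ortho hydroxyl is held in a hydrogen bond to the ketone and reacts much more slowly.

Step 11
Reactants: 15 1-{2,4-bis[(tert-butyldimethylsilyl)oxy]-6-hydroxyphenyl}ethanone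
Product: 16 1-{2,4-bis[(tert-butyldimethylsilyl)oxy]-6-[(3-methylbut-2-en-1-yl)oxy]phenyl}ethanone
Conditions: 3-methylbut-2-en-1-ol, PPh3, DIAD, THF, 0 °C → rt
Reagents that add atoms: 3-methylbut-2-en-1-ol, CC(C)=CCO
Why: Mitsunobu etherification alkylates the acidic hydrogen-bonded phenol at the primary carbon of prenol under neutral conditions that should keep the aryl silyl ethers intact.

Step 12
Reactants: 16 1-{2,4-bis[(tert-butyldimethylsilyl)oxy]-6-[(3-methylbut-2-en-1-yl)oxy]phenyl}ethanone
Product: 19 1-{2,4-bis[(tert-butyldimethylsilyl)oxy]-6-hydroxy-3-(3-methylbut-2-en-1-yl)phenyl}ethanone, via ortho-dienone 17 (not isolated), via para-dienone 18 (not isolated)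
Conditions: PhNEt2, 200 °C
Reagents that add atoms: none
Why: Aromatic Claisen rearrangement to the free ortho carbon followed by Cope rearrangement of the crowded ortho-dienone should move the allyl unit, after double allylic inversion a normal prenyl group, to the carbon para to the ether oxygen between the two silyloxy groups, and tautomerisation then restores the phenol.

Step 13
Reactants: 19 1-{2,4-bis[(tert-butyldimethylsilyl)oxy]-6-hydroxy-3-(3-methylbut-2-en-1-yl)phenyl}ethanone
Product: 21 5,7-bis[(tert-butyldimethylsilyl)oxy]-6-(3-methylbut-2-en-1-yl)-4H-chromen-4-one, via enaminone 20 (not isolated)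
Conditions: Me2NCH(OMe)2, toluene, 90 °C; then TsOH·H2O (cat.), CH2Cl2, rt
Reagents that add atoms: N,N-dimethylformamide dimethyl acetal, COC(OC)N(C)C
Why: Condensation of the methyl ketone with the formamide acetal gives an enaminone that cyclises by conjugate addition of the only free phenol (the one next to C–H) and loss of dimethylamine, the standard enaminone chromone synthesis, so the prenyl group should end up at C6.

Step 14
Reactants: 13 {(S)-2-methyl-2-[(1E)-4-methylpenta-1,3-dien-1-yl]-8-(triisopropylsilyloxy)chroman-6-yl}boronic acid; 21 5,7-bis[(tert-butyldimethylsilyl)oxy]-6-(3-methylbut-2-en-1-yl)-4H-chromen-4-one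
Product: 22 (2S)-5,7-bis[(tert-butyldimethylsilyl)oxy]-2-{(2S)-2-methyl-2-[(1E)-4-methylpenta-1,3-dien-1-yl]-8-(triisopropylsilyloxy)chroman-6-yl}-6-(3-methylbut-2-en-1-yl)chroman-4-one
Conditions: Pd(OCOCF3)2 (5 mol %), (R)-t-BuPyOX (6 mol %), NH4PF6, H2O, ClCH2CH2Cl, 60 °C
Reagents that add atoms: none
Why: In this asymmetric conjugate arylation of a chromone, cationic divalent palladium bearing the pyridine–oxazoline ligand transmetalates the arylboronic acid, inserts the chromone C2=C3 bond on the ligand-controlled face and is released by protonolysis of the palladium enolate, and the (R)-ligand, the antipode of the one expected by analogy to give (2R)-flavanones, should set the new C2 centre as (S) under catalyst control because the chroman centre is remote (the ligand antipode is exchanged if the sense proves opposite).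

Step 15
Reactants: 22 (2S)-5,7-bis[(tert-butyldimethylsilyl)oxy]-2-{(2S)-2-methyl-2-[(1E)-4-methylpenta-1,3-dien-1-yl]-8-(triisopropylsilyloxy)chroman-6-yl}-6-(3-methylbut-2-en-1-yl)chroman-4-one
Product: 23 (2S)-5,7-dihydroxy-2-{(2S)-8-hydroxy-2-methyl-2-[(1E)-4-methylpenta-1,3-dien-1-yl]chroman-6-yl}-6-(3-methylbut-2-en-1-yl)chroman-4-one
Conditions: Bu4NF, AcOH, THF, 0 °C → rt
Reagents that add atoms: none
Why: Acetic-acid-buffered fluoride cleaves the three aryl silyl ethers under conditions too mild to open the flavanone by retro-oxa-Michael reaction or to ionise the tertiary allylic aryl ether, so both stereocentres and all alkenes should survive.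

Compound list
1 | 2-bromo-3-methylphenol | Cc1cccc(O)c1Br | starting material
2 | (2-bromo-3-methylphenoxy)triisopropylsilane | Cc1cccc(O[Si](C(C)C)(C(C)C)C(C)C)c1Br | intermediate
3 | [2-bromo-3-(bromomethyl)phenoxy]triisopropylsilane | BrCc1cccc(O[Si](C(C)C)(C(C)C)C(C)C)c1Br | intermediate
4 | (R)-2-methylglycidol, (R)-(2-methyloxiran-2-yl)methanol | OC[C@]1(C)CO1 | starting material
5 | (S)-triethyl[(2-methyloxiran-2-yl)methoxy]silane | CC[Si](CC)(CC)OC[C@]1(C)CO1 | intermediate
6 | {2-bromo-3-[(triisopropylsilyl)oxy]benzyl}magnesium bromide | Br[Mg]Cc1cccc(O[Si](C(C)C)(C(C)C)C(C)C)c1Br | intermediate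
7 | bromomagnesium (S)-4-{2-bromo-3-[(triisopropylsilyl)oxy]phenyl}-2-methyl-1-[(triethylsilyl)oxy]butan-2-olate | CC[Si](CC)(CC)OC[C@](O[Mg]Br)(C)CCc1cccc(O[Si](C(C)C)(C(C)C)C(C)C)c1Br | intermediate
8 | (S)-2-methyl-2-[(triethylsilyloxy)methyl]-8-(triisopropylsilyloxy)chroman | CC[Si](CC)(CC)OC[C@]1(C)CCc2cccc(O[Si](C(C)C)(C(C)C)C(C)C)c2O1 | intermediate
9 | (S)-2-methyl-6-(4,4,5,5-tetramethyl-1,3,2-dioxaborolan-2-yl)-2-[(triethylsilyloxy)methyl]-8-(triisopropylsilyloxy)chroman | CC[Si](CC)(CC)OC[C@]1(C)CCc2cc(B3OC(C)(C)C(C)(C)O3)cc(O[Si](C(C)C)(C(C)C)C(C)C)c2O1 | intermediate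
10 | (S)-2-methyl-6-(4,4,5,5-tetramethyl-1,3,2-dioxaborolan-2-yl)-8-(triisopropylsilyloxy)chroman-2-carbaldehyde | O=C[C@]1(C)CCc2cc(B3OC(C)(C)C(C)(C)O3)cc(O[Si](C(C)C)(C(C)C)C(C)C)c2O1 | intermediate
11 | (E)-3-[(S)-2-methyl-6-(4,4,5,5-tetramethyl-1,3,2-dioxaborolan-2-yl)-8-(triisopropylsilyloxy)chroman-2-yl]prop-2-enal | O=C/C=C/[C@]1(C)CCc2cc(B3OC(C)(C)C(C)(C)O3)cc(O[Si](C(C)C)(C(C)C)C(C)C)c2O1 | intermediate
12 | (S)-2-methyl-2-[(1E)-4-methylpenta-1,3-dien-1-yl]-6-(4,4,5,5-tetramethyl-1,3,2-dioxaborolan-2-yl)-8-(triisopropylsilyloxy)chroman | CC(C)=C/C=C/[C@]1(C)CCc2cc(B3OC(C)(C)C(C)(C)O3)cc(O[Si](C(C)C)(C(C)C)C(C)C)c2O1 | intermediate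
13 | {(S)-2-methyl-2-[(1E)-4-methylpenta-1,3-dien-1-yl]-8-(triisopropylsilyloxy)chroman-6-yl}boronic acid | CC(C)=C/C=C/[C@]1(C)CCc2cc(B(O)O)cc(O[Si](C(C)C)(C(C)C)C(C)C)c2O1 | intermediate
14 | 2,4,6-trihydroxyacetophenone | CC(=O)c1c(O)cc(O)cc1O | starting material
15 | 1-{2,4-bis[(tert-butyldimethylsilyl)oxy]-6-hydroxyphenyl}ethanone | CC(=O)c1c(O)cc(O[Si](C)(C)C(C)(C)C)cc1O[Si](C)(C)C(C)(C)C | intermediate
16 | 1-{2,4-bis[(tert-butyldimethylsilyl)oxy]-6-[(3-methylbut-2-en-1-yl)oxy]phenyl}ethanone | CC(=O)c1c(OCC=C(C)C)cc(O[Si](C)(C)C(C)(C)C)cc1O[Si](C)(C)C(C)(C)C | intermediate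
17 | 2-acetyl-3,5-bis[(tert-butyldimethylsilyl)oxy]-6-(2-methylbut-3-en-2-yl)cyclohexa-2,4-dien-1-one | CC(=O)C1=C(O[Si](C)(C)C(C)(C)C)C=C(O[Si](C)(C)C(C)(C)C)C(C(C)(C)C=C)C1=O | intermediate
18 | 2-acetyl-3,5-bis[(tert-butyldimethylsilyl)oxy]-4-(3-methylbut-2-en-1-yl)cyclohexa-2,5-dien-1-one | CC(=O)C1=C(O[Si](C)(C)C(C)(C)C)C(CC=C(C)C)C(O[Si](C)(C)C(C)(C)C)=CC1=O | intermediate
19 | 1-{2,4-bis[(tert-butyldimethylsilyl)oxy]-6-hydroxy-3-(3-methylbut-2-en-1-yl)phenyl}ethanone | CC(=O)c1c(O)cc(O[Si](C)(C)C(C)(C)C)c(CC=C(C)C)c1O[Si](C)(C)C(C)(C)C | intermediate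
20 | (E)-1-{2,4-bis[(tert-butyldimethylsilyl)oxy]-6-hydroxy-3-(3-methylbut-2-en-1-yl)phenyl}-3-(dimethylamino)prop-2-en-1-one | CN(C)/C=C/C(=O)c1c(O)cc(O[Si](C)(C)C(C)(C)C)c(CC=C(C)C)c1O[Si](C)(C)C(C)(C)C | intermediate
21 | 5,7-bis[(tert-butyldimethylsilyl)oxy]-6-(3-methylbut-2-en-1-yl)-4H-chromen-4-one | O=c1ccoc2cc(O[Si](C)(C)C(C)(C)C)c(CC=C(C)C)c(O[Si](C)(C)C(C)(C)C)c12 | intermediate
22 | (2S)-5,7-bis[(tert-butyldimethylsilyl)oxy]-2-{(2S)-2-methyl-2-[(1E)-4-methylpenta-1,3-dien-1-yl]-8-(triisopropylsilyloxy)chroman-6-yl}-6-(3-methylbut-2-en-1-yl)chroman-4-one | CC(C)=C/C=C/[C@]1(C)CCc2cc([C@@H]3CC(=O)c4c(cc(O[Si](C)(C)C(C)(C)C)c(CC=C(C)C)c4O[Si](C)(C)C(C)(C)C)O3)cc(O[Si](C(C)C)(C(C)C)C(C)C)c2O1 | intermediate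
23 | (2S)-5,7-dihydroxy-2-{(2S)-8-hydroxy-2-methyl-2-[(1E)-4-methylpenta-1,3-dien-1-yl]chroman-6-yl}-6-(3-methylbut-2-en-1-yl)chroman-4-one | CC(C)=C/C=C/[C@]1(C)CCc2cc([C@@H]3CC(=O)c4c(cc(O)c(CC=C(C)C)c4O)O3)cc(O)c2O1 | target

Total step count: 15
Longest linear sequence: 10 steps (steps 1, 2, 4, 5, 6, 7, 8, 9, 14, 15)

Steps most likely to fail

Step 4 (key step). The risks are homocoupling of the benzylic halide during magnesium insertion, magnesium-halide-induced rearrangement of the oxirane before the cuprate attacks, and slow hand-over of the magnesium alkoxide to palladium so that reduction of the aryl bromide outruns etherification. The fallback takes the annulation apart into two purified operations and moves the ring closure from palladium to copper. It sets out from 3 and 5: the Grignard reagent from 3 opens 5 under CuI catalysis, and aqueous work-up gives (S)-4-[2-bromo-3-(triisopropylsilyloxy)phenyl]-2-methyl-1-(triethylsilyloxy)butan-2-ol F1. F1 is then cyclised by Ullmann etherification (CuI, 3,4,7,8-tetramethyl-1,10-phenanthroline, Cs2CO3, toluene, 110 °C), which rejoins the route at 8.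

Step 14. The risks are coordination and insertion of the 1,3-diene into the arylpalladium species, slow insertion of the electron-rich bis(silyloxy)chromone so that protodeboronation dominates, and erosion of facial selectivity. The fallback builds ring C by O1–C2 bond formation instead of C2–aryl bond formation. It sets out from 12 and 19: Matteson homologation of 12 with LiCHCl2 (THF, −100 °C → rt) and oxidation with NaBO3·4H2O gives (S)-2-methyl-2-[(1E)-4-methylpenta-1,3-dien-1-yl]-8-(triisopropylsilyloxy)chroman-6-carbaldehyde F2. Claisen–Schmidt condensation of F2 with 19 (LiN(SiMe3)2, THF, −78 °C → rt) gives the 2'-hydroxychalcone (E)-1-{2,4-bis[(tert-butyldimethylsilyl)oxy]-6-hydroxy-3-(3-methylbut-2-en-1-yl)phenyl}-3-{(S)-2-methyl-2-[(1E)-4-methylpenta-1,3-dien-1-yl]-8-(triisopropylsilyloxy)chroman-6-yl}prop-2-en-1-one F3. Intramolecular oxa-Michael addition of F3 under a quinine- or quinidine-derived bifunctional thiourea catalyst (the pseudoenantiomer that furnishes the drawn configuration of 22; toluene, rt) closes ring C; the minor C2 epimer is a diastereomer because the chroman centre is fixed and is removed by chromatography, which rejoins the route at 22.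

Step 12. The risks are tautomerisation of the ortho-dienone before the Cope shift, which would leave a reverse-prenyl group at the ortho carbon, thermal loss of the prenyl group, and silyl migration at 200 °C. The fallback sets the regiochemistry at the chromone stage, where only one ortho position is open, and sets out from 14. Me2NCH(OMe)2 followed by aqueous HCl converts 14 into 5,7-dihydroxy-4H-chromen-4-one F4. Silylation of the non-chelated hydroxyl (TBSCl, imidazole) gives 7-[(tert-butyldimethylsilyl)oxy]-5-hydroxy-4H-chromen-4-one F5, and Mitsunobu allylation (allyl alcohol, PPh3, DIAD) gives 5-(allyloxy)-7-[(tert-butyldimethylsilyl)oxy]-4H-chromen-4-one F6. Eu(fod)3-catalysed Claisen rearrangement delivers the allyl group to C6, giving 6-allyl-7-[(tert-butyldimethylsilyl)oxy]-5-hydroxy-4H-chromen-4-one F7. Cross-metathesis with 2-methylbut-2-ene (second-generation Grubbs catalyst, CH2Cl2, 40 °C) gives 7-[(tert-butyldimethylsilyl)oxy]-5-hydroxy-6-(3-methylbut-2-en-1-yl)-4H-chromen-4-one F8, and silylation of the 5-hydroxyl (TBSOTf, 2,6-lutidine) rejoins the route at 21.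

Further compounds
F1 | step 4 | (S)-4-[2-bromo-3-(triisopropylsilyloxy)phenyl]-2-methyl-1-(triethylsilyloxy)butan-2-ol | CC[Si](CC)(CC)OC[C@](O)(C)CCc1cccc(O[Si](C(C)C)(C(C)C)C(C)C)c1Br
F2 | step 14 | (S)-2-methyl-2-[(1E)-4-methylpenta-1,3-dien-1-yl]-8-(triisopropylsilyloxy)chroman-6-carbaldehyde | CC(C)=C/C=C/[C@]1(C)CCc2cc(C=O)cc(O[Si](C(C)C)(C(C)C)C(C)C)c2O1
F3 | step 14 | (E)-1-{2,4-bis[(tert-butyldimethylsilyl)oxy]-6-hydroxy-3-(3-methylbut-2-en-1-yl)phenyl}-3-{(S)-2-methyl-2-[(1E)-4-methylpenta-1,3-dien-1-yl]-8-(triisopropylsilyloxy)chroman-6-yl}prop-2-en-1-one | CC(C)=C/C=C/[C@]1(C)CCc2cc(/C=C/C(=O)c3c(O)cc(O[Si](C)(C)C(C)(C)C)c(CC=C(C)C)c3O[Si](C)(C)C(C)(C)C)cc(O[Si](C(C)C)(C(C)C)C(C)C)c2O1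
F4 | step 12 | 5,7-dihydroxy-4H-chromen-4-one | O=c1ccoc2cc(O)cc(O)c12
F5 | step 12 | 7-[(tert-butyldimethylsilyl)oxy]-5-hydroxy-4H-chromen-4-one | O=c1ccoc2cc(O[Si](C)(C)C(C)(C)C)cc(O)c12
F6 | step 12 | 5-(allyloxy)-7-[(tert-butyldimethylsilyl)oxy]-4H-chromen-4-one | O=c1ccoc2cc(O[Si](C)(C)C(C)(C)C)cc(OCC=C)c12
F7 | step 12 | 6-allyl-7-[(tert-butyldimethylsilyl)oxy]-5-hydroxy-4H-chromen-4-one | O=c1ccoc2cc(O[Si](C)(C)C(C)(C)C)c(CC=C)c(O)c12
F8 | step 12 | 7-[(tert-butyldimethylsilyl)oxy]-5-hydroxy-6-(3-methylbut-2-en-1-yl)-4H-chromen-4-one | O=c1ccoc2cc(O[Si](C)(C)C(C)(C)C)c(CC=C(C)C)c(O)c12
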